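**Retrosynthetic overview**
- The target is reached by global hydrogenolysis of its penta-O-benzyl ether. Rings A (resorcinol part), B (4-oxyphenyl) and D (acylphloroglucinol) are bought as arenes, so only pyran ring C is built.
- Ring C is cut at C2–C3 and C4–C4a in one retro-[4+2] (catalytic enantioselective oxa-Povarov reaction): an O-aryl oxocarbenium ion (O1=C2 with C8a=C4a of ring A, a cationic 2-oxadiene) plus a ring-D styrene (C3=C4).
- Enabling feature: C2 carries O1 and the para-oxygenated ring B; C4 is benzylic to ring D, whose three oxygens sit ortho, ortho and para to it; C4a is ortho to O1 and para to the C7 oxygen. The positive charge can therefore pass from C2 to C4 to ring A.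
- Oxocarbenium precursor: an O-aryl O-pivaloyl acetal from 4-(benzyloxy)benzaldehyde, pivaloyl chloride and 3-(benzyloxy)phenol, in which the pivalate is the only group that can leave.
- Styrene: phloroglucinol, then C-dodecanoylation, formylation, tri-O-benzylation, methylenation. Ring order: A, B and D preformed; ring C closed last, with both stereocentres.

Key step: step 7

Assumption: the catalyst written in step 7, (S,S)-IDPi = HN[P(=NSO2CF3)(O2C36H16F12)]2 (C74H33F30N3O8P2S2; O2C36H16F12 = (S)-3,3'-bis[3,5-bis(trifluoromethyl)phenyl]-1,1'-binaphthalene-2,2'-diolate), is taken to give the (2R,4R) series; if the first experiment shows the opposite sense, its (R,R)-antipode is used in the same way.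

**Route**

Step 1
Reactants: 1 phloroglucinol; 2 dodecanoyl chloride
Product: 3 1-(2,4,6-trihydroxyphenyl)dodecan-1-one
Conditions: AlCl3 (3.5 equiv), PhNO2, 0 °C to 60 °C; then ice/aq. HCl
Reagents that add atoms: none
Why: Friedel–Crafts acylation of the threefold symmetric, very electron-rich ring, which should stop after one acyl group because the chelated aryl ketone is deactivated; no stereocentre is formed.

Step 2
Reactants: 3 1-(2,4,6-trihydroxyphenyl)dodecan-1-one
Product: 5 3-dodecanoyl-2,4,6-trihydroxybenzaldehyde, via iminium chloride 4 (not isolated)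
Conditions: POCl3 (1.1 equiv), DMF (1.2 equiv), EtOAc, 0 °C to rt; then H2O, 50 °C
Reagents that add atoms: N,N-dimethylformamide, CN(C)C=O; water, O
Why: Vilsmeier–Haack formylation, in which the two remaining ring positions of 3 are equivalent and activated by three hydroxyl groups, so one equivalent of the chloroiminium reagent should give a single mono-iminium salt 4 that water hydrolyses to the aldehyde; no stereocentre is formed.

Step 3
Reactants: 5 3-dodecanoyl-2,4,6-trihydroxybenzaldehyde
Product: 6 2,4,6-tris(benzyloxy)-3-dodecanoylbenzaldehyde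
Conditions: BnBr (3.6 equiv), K2CO3 (4 equiv), DMF, 60 °C
Reagents that add atoms: benzyl bromide, BrCc1ccccc1
Why: Williamson ether synthesis, in which the two carbonyl groups lower the nucleophilicity of the ring so that the phenoxides should react at oxygen, while heat and excess reagent are meant to carry the doubly chelated hydroxyl along; no stereocentre is formed.

Step 4
Reactants: 6 2,4,6-tris(benzyloxy)-3-dodecanoylbenzaldehyde
Product: 7 1-[2,4,6-tris(benzyloxy)-3-ethenylphenyl]dodecan-1-one
Conditions: Ph3PCH3Br (1.2 equiv), KOtBu (1.15 equiv), THF, −78 °C to 0 °C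
Reagents that add atoms: methyltriphenylphosphonium bromide, C[P+](c1ccccc1)(c1ccccc1)c1ccccc1.[Br-]
Why: Wittig methylenation, in which the unstabilised ylide should add to the aldehyde much faster than to the ketone shielded by two ortho benzyloxy groups and the undecyl chain; no stereocentre is formed.

Step 5
Reactants: 8 4-(benzyloxy)benzaldehyde
Product: 9 chloro[4-(benzyloxy)phenyl]methyl 2,2-dimethylpropanoate (racemic)
Conditions: pivaloyl chloride (1.1 equiv), ZnCl2 (2 mol %), CH2Cl2, 0 °C to rt; volatiles removed, used crude
Reagents that add atoms: pivaloyl chloride, CC(C)(C)C(=O)Cl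
Why: ZnCl2-catalysed addition of an acyl chloride across the aldehyde C=O (α-chloroalkyl ester formation), an atom-economical equilibrium pushed by a slight excess of the acyl chloride; the new centre is racemic and is erased again in step 7.

Step 6
Reactants: 9 chloro[4-(benzyloxy)phenyl]methyl 2,2-dimethylpropanoate; 10 3-(benzyloxy)phenol
Product: 11 [3-(benzyloxy)phenoxy][4-(benzyloxy)phenyl]methyl 2,2-dimethylpropanoate (racemic)
Conditions: Cs2CO3 (1.2 equiv), MeCN, 0 °C; filtration through basic alumina
Reagents that add atoms: none
Why: Williamson-type O-alkylation of a phenoxide by an α-chloroalkyl ester (acyloxyalkyl aryl ether formation), in which the caesium phenoxide in MeCN should favour O- over C-attack and the tert-butyl group shields the ester carbonyl from acyl transfer; the acetal centre is racemic and of no consequence.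

Step 7
Reactants: 11 [3-(benzyloxy)phenoxy][4-(benzyloxy)phenyl]methyl 2,2-dimethylpropanoate (1.3 equiv); 7 1-[2,4,6-tris(benzyloxy)-3-ethenylphenyl]dodecan-1-one
Product: 14 1-{2,4,6-tris(benzyloxy)-3-[(2R,4R)-7-(benzyloxy)-2-[4-(benzyloxy)phenyl]-3,4-dihydro-2H-chromen-4-yl]phenyl}dodecan-1-one, via aryl oxocarbenium ion 12 (not isolated), via C4 benzylic cation 13 (not isolated)
Conditions: (S,S)-IDPi HN[P(=NSO2CF3)(O2C36H16F12)]2 (5 mol %), CHCl3, 4 Å MS, −60 °C; Et3N quench at −60 °C
Reagents that add atoms: none
Why: Proposed new method: a catalytic enantioselective oxa-Povarov reaction (formal inverse-electron-demand [4+2] of a cationic 2-oxadiene with an alkene); the closest known reactions are the racemic Lewis-acid-promoted oxa-Povarov annulation of O-aryl acetals with styrenes, chiral-phosphoric-acid-catalysed Povarov reactions and IDPi-controlled Prins additions of styrenes to oxocarbenium ions. The confined strong acid protonates the pivalate carbonyl of 11 and, because the acyloxy oxygen is a much poorer donor and pivalic acid a much better leaving group than the aryloxy group, ionisation can only give the O-aryl oxocarbenium ion 12 as a contact ion pair with the chiral anion. The terminal CH2 of styrene 7 adds to C2 on the face left open by the anion (catalyst control of C2, C2–C3 bond), which moves the charge to C4, where the two ortho and the para benzyloxy groups of ring D stabilise cation 13. Ring C then closes by an intramolecular Friedel–Crafts alkylation, a 6-membered closure that is exo with respect to the C4 cation and has the arene bond C8a=C4a inside the new ring, through a chair-like transition state with both aryl groups pseudo-equatorial, so that C4 is set cis to C2 by substrate control (C4–C4a bond). The step needs site selectivity on ring A and regioselectivity on the alkene: attack by the ring carbon para to the benzyloxy group is favoured over the carbon flanked by both oxygens for steric and electronic reasons, and the styrene can only react at its CH2 terminus because the other orientation gives a primary cation. Loss of the proton from the arenium ion returns the acid, and low temperature with a small excess of 11 is meant to suppress acid-induced dimerisation of 7 and ionisation of the product at C2.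

Step 8
Reactants: 14 1-{2,4,6-tris(benzyloxy)-3-[(2R,4R)-7-(benzyloxy)-2-[4-(benzyloxy)phenyl]-3,4-dihydro-2H-chromen-4-yl]phenyl}dodecan-1-one
Product: 15 1-{2,4,6-trihydroxy-3-[(2R,4R)-7-hydroxy-2-(4-hydroxyphenyl)-3,4-dihydro-2H-chromen-4-yl]phenyl}dodecan-1-one
Conditions: H2 (1 atm), Pd(OH)2 on carbon, EtOAc/MeOH, rt
Reagents that add atoms: none
Why: Hydrogenolysis of five aryl benzyl ethers on palladium under neutral conditions, as is standard for benzylated flavans; the cyclic benzylic C2–O bond and the hindered, chelation-deactivated aryl ketone should survive at 1 atm if the reaction is stopped after uptake of five equivalents of H2, and neither stereocentre is touched.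

**Compound list**
1 | phloroglucinol (benzene-1,3,5-triol) | Oc1cc(O)cc(O)c1 | starting material
2 | dodecanoyl chloride | CCCCCCCCCCCC(=O)Cl | starting material
3 | 1-(2,4,6-trihydroxyphenyl)dodecan-1-one | CCCCCCCCCCCC(=O)c1c(O)cc(O)cc1O | intermediate
4 | [(3-dodecanoyl-2,4,6-trihydroxyphenyl)methylidene]dimethylammonium chloride (not isolated) | CCCCCCCCCCCC(=O)c1c(O)cc(O)c(C=[N+](C)C)c1O.[Cl-] | intermediate
5 | 3-dodecanoyl-2,4,6-trihydroxybenzaldehyde | CCCCCCCCCCCC(=O)c1c(O)cc(O)c(C=O)c1O | intermediate
6 | 2,4,6-tris(benzyloxy)-3-dodecanoylbenzaldehyde | CCCCCCCCCCCC(=O)c1c(OCc2ccccc2)cc(OCc2ccccc2)c(C=O)c1OCc1ccccc1 | intermediate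
7 | 1-[2,4,6-tris(benzyloxy)-3-ethenylphenyl]dodecan-1-one | CCCCCCCCCCCC(=O)c1c(OCc2ccccc2)cc(OCc2ccccc2)c(C=C)c1OCc1ccccc1 | intermediate
8 | 4-(benzyloxy)benzaldehyde | O=Cc1ccc(OCc2ccccc2)cc1 | starting material
9 | chloro[4-(benzyloxy)phenyl]methyl 2,2-dimethylpropanoate (racemic) | CC(C)(C)C(=O)OC(Cl)c1ccc(OCc2ccccc2)cc1 | intermediate
10 | 3-(benzyloxy)phenol | Oc1cccc(OCc2ccccc2)c1 | starting material
11 | [3-(benzyloxy)phenoxy][4-(benzyloxy)phenyl]methyl 2,2-dimethylpropanoate (racemic) | CC(C)(C)C(=O)OC(Oc1cccc(OCc2ccccc2)c1)c1ccc(OCc2ccccc2)cc1 | intermediate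
12 | (E)-[3-(benzyloxy)phenyl]{[4-(benzyloxy)phenyl]methylidene}oxonium, ion pair with the catalyst anion (not isolated) | C(Oc1ccc(/C=[O+]/c2cccc(OCc3ccccc3)c2)cc1)c1ccccc1 | intermediate
13 | (3R)-3-[3-(benzyloxy)phenoxy]-3-[4-(benzyloxy)phenyl]-1-[2,4,6-tris(benzyloxy)-3-dodecanoylphenyl]propan-1-ylium (not isolated) | CCCCCCCCCCCC(=O)c1c(OCc2ccccc2)cc(OCc2ccccc2)c([CH+]C[C@H](c2ccc(OCc3ccccc3)cc2)Oc2cccc(OCc3ccccc3)c2)c1OCc1ccccc1 | intermediate
14 | 1-{2,4,6-tris(benzyloxy)-3-[(2R,4R)-7-(benzyloxy)-2-[4-(benzyloxy)phenyl]-3,4-dihydro-2H-chromen-4-yl]phenyl}dodecan-1-one (2,4-cis) | CCCCCCCCCCCC(=O)c1c(OCc2ccccc2)cc(OCc2ccccc2)c([C@@H]2C[C@H](c3ccc(OCc4ccccc4)cc3)Oc3cc(OCc4ccccc4)ccc32)c1OCc1ccccc1 | intermediate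
15 | 1-{2,4,6-trihydroxy-3-[(2R,4R)-7-hydroxy-2-(4-hydroxyphenyl)-3,4-dihydro-2H-chromen-4-yl]phenyl}dodecan-1-one (2,4-cis) | CCCCCCCCCCCC(=O)c1c(O)cc(O)c([C@@H]2C[C@H](c3ccc(O)cc3)Oc3cc(O)ccc32)c1O | target

**Step count**
Total steps: 8. Longest linear sequence: 6 (steps 1, 2, 3, 4, 7, 8); the acetal branch (steps 5, 6) joins at step 7.

**Steps most likely to fail**

Step 7. What may go wrong: weak facial discrimination of a conformationally mobile acyclic oxocarbenium ion by the chiral anion, acid-induced oligomerisation of the electron-rich styrene, or erosion of configuration by ionisation of the product at C2. The fallback sets out from 11 and 7 and comes back at 14. The annulation would be run as the known achiral Lewis-acid oxa-Povarov reaction (BF3·OEt2, 1.1 equiv, CH2Cl2, −78 °C). Lewis-acid ionisation of α-acyloxy ethers to oxocarbenium ions and the Lewis-acid-promoted annulation of O-aryl oxocarbenium ions with styrenes to 2,4-cis-chromans are both established. This should give the cis cycloadduct as a racemate, that is 14 together with its mirror image, 1-{2,4,6-tris(benzyloxy)-3-[(2S,4S)-7-(benzyloxy)-2-[4-(benzyloxy)phenyl]-3,4-dihydro-2H-chromen-4-yl]phenyl}dodecan-1-one F1. Preparative chromatography on a chiral stationary phase (amylose tris(3,5-dimethylphenylcarbamate) on silica, hexane/2-propanol) would then separate the two and return 14, with the absolute configuration to be assigned by electronic circular dichroism or X-ray analysis of a heavy-atom derivative.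

Step 6. What may go wrong: acyl transfer from the ester carbonyl to the phenoxide, C-alkylation of the ambident phenoxide, reversal of the chloro ester to aldehyde, or ionisation and hydrolysis of the acetal during isolation. The fallback sets out from 10 and comes back at 11, and it also by-passes step 5. Compound 10 would be acylated with commercial 4-(benzyloxy)benzoyl chloride (Et3N, cat. DMAP, CH2Cl2, 0 °C) to the aryl ester 3-(benzyloxy)phenyl 4-(benzyloxy)benzoate F2. Reduction with diisobutylaluminium hydride, (i-Bu)2AlH, in CH2Cl2 at −78 °C should stop at the tetrahedral aluminium hemiacetal, diisobutylaluminium [3-(benzyloxy)phenoxy][4-(benzyloxy)phenyl]methoxide F3. This is acylated in the same flask with pivalic anhydride, pyridine and DMAP (−78 °C to 0 °C) to give 11, by the reductive acylation of esters to α-acyloxy ethers.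

Step 3. What may go wrong: incomplete O-alkylation of the hydroxyl chelated between two carbonyl groups, and competing C-benzylation. The fallback sets out from 3 and comes back at 7, so that steps 2 and 4 are not needed either. Compound 3 would be tri-O-benzylated (benzyl bromide, K2CO3, DMF, 60 °C; each ortho hydroxyl is here chelated to one carbonyl only) to 1-[2,4,6-tris(benzyloxy)phenyl]dodecan-1-one F4. Iodination at one of the two equivalent ring positions (N-iodosuccinimide, cat. CF3CO2H, MeCN, 0 °C) would give 1-[2,4,6-tris(benzyloxy)-3-iodophenyl]dodecan-1-one F5. Suzuki–Miyaura vinylation (potassium vinyltrifluoroborate, [1,1'-bis(diphenylphosphino)ferrocene]palladium dichloride, Cs2CO3, THF/H2O, 70 °C) would then give 7.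

**Further compounds**
F1 | step 7 | 1-{2,4,6-tris(benzyloxy)-3-[(2S,4S)-7-(benzyloxy)-2-[4-(benzyloxy)phenyl]-3,4-dihydro-2H-chromen-4-yl]phenyl}dodecan-1-one | CCCCCCCCCCCC(=O)c1c(OCc2ccccc2)cc(OCc2ccccc2)c([C@H]2C[C@@H](c3ccc(OCc4ccccc4)cc3)Oc3cc(OCc4ccccc4)ccc32)c1OCc1ccccc1
F2 | step 6 | 3-(benzyloxy)phenyl 4-(benzyloxy)benzoate | O=C(Oc1cccc(OCc2ccccc2)c1)c1ccc(OCc2ccccc2)cc1
F3 | step 6 | diisobutylaluminium [3-(benzyloxy)phenoxy][4-(benzyloxy)phenyl]methoxide (racemic, not isolated) | CC(C)C[Al](CC(C)C)OC(Oc1cccc(OCc2ccccc2)c1)c1ccc(OCc2ccccc2)cc1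
F4 | step 3 | 1-[2,4,6-tris(benzyloxy)phenyl]dodecan-1-one | CCCCCCCCCCCC(=O)c1c(OCc2ccccc2)cc(OCc2ccccc2)cc1OCc1ccccc1
F5 | step 3 | 1-[2,4,6-tris(benzyloxy)-3-iodophenyl]dodecan-1-one | CCCCCCCCCCCC(=O)c1c(OCc2ccccc2)cc(OCc2ccccc2)c(I)c1OCc1ccccc1
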